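Time is what separates these flasks: they share their charges and their end at 2.5 min, but not the time electrophile and nucleophile spend together warm.

common to all: buffer base 40.0 mM; buffer acid 2.00 mM; protic impurity 4.00 mM; time 2.5 min
- birch: electrophile 20 mM (fed, over 1.0 min); nucleophile 30.0 mM; temperature 35 °C; all else is in the flask from the start; the feed brings no volume worth counting
- alder: electrophile 20 mM (in portions, 4, over 1.0 min); nucleophile 30.0 mM; temperature 35 °C; first portion at the start, last at 1.0 min
- oak: electrophile 20 mM; nucleophile 30.0 mM; temperature 35 °C; everything together at the start
- ash: electrophile 20 mM; nucleophile 30.0 mM (fed, over 1.0 min); the addition at 15 °C, then warmed to 35 °C; the feed brings no volume worth counting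
- maple: electrophile 20 mM; nucleophile 30.0 mM; everything together at the start at 15 °C, warmed to 35 °C at 1.0 min

    electrophile + nucleophile → acid + target + leaving group (k1 = 0.0821 /M/s, Ea1 = 52.0 kJ/mol)
    protonated nucleophile ⇌ nucleophile + acid, settled at all times (K2 = 3.2 × 10⁻⁸ M, ΔH2 = −73.0 kJ/mol)
    buffer acid ⇌ buffer base + acid, settled at all times (K3 = 6.3 × 10⁻⁵ M, ΔH3 = −53.0 kJ/mol)
    electrophile + protic impurity → quenched substrate (k4 = 0.0799 /M/s, Ea4 = 56.0 kJ/mol)
    (constants at 35 °C)

- acid is the free proton; pH is minus the decimal logarithm of its molar concentration
- the list of constants is for 35 °C, to be carried to other temperatures by the activation energies and enthalpies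

1. the flask that comes out highest in amount of target, in percent of the electrophile charged, or "all alike" when all lie within 1.5 percentage points (birch / alder / oak / ash / maple / all alike)
2. target at the end, in percent of the electrophile charged, birch
3. target at the end, in percent of the electrophile charged, alder
4. target at the end, in percent of the electrophile charged, oak
5. target at the end, in percent of the electrophile charged, ash
6. target at the end, in percent of the electrophile charged, maple

The protons come first. Buffer acid, at 6.3 × 10⁻⁵ M, is a far stronger acid than protonated nucleophile, at 3.2 × 10⁻⁸ M, so its 2.00 mM pass to nucleophile at once. Free nucleophile therefore begins at b = 28.0 mM. For the same reason each acid released with a target goes to nucleophile and not to buffer base, so free nucleophile falls by two for each target formed: once by reaction, once by protonation.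

Let P be the target, a the electrophile charge and k the rate constant of the making step. Then dP/dt = k(a − P)(b − 2P). The impurity is set aside here, because its pseudo-first-order constant 0.0192 /min is smaller than the 0.138 /min of nucleophile. Partial fractions integrate this rate in closed form: P/a = b(1 − G)/(2a − Gb), where G = exp(−sθ), s = (2a − b)k = 0.0591 /min, and θ is the time the pair has had. For oak, θ is the whole 2.5 min, which gives 24.3%.

The other flasks need a shorter θ. In birch the average electrophile arrives halfway through the feed, and the portions of alder arrive on average at that same moment, so both have 2.00 min. At 15 °C the making step runs at f = 0.244 of its warm rate, about a quarter, so the cold period of maple counts as 0.244 min and the whole run of maple as 1.74 min. Ash is colder still in effect, because during its cold period its nucleophile stands on average at half its charge, so that period counts as 0.122 min and the whole run of ash as 1.62 min. This is the effective time θ: the span at full temperature and full charge that gives the same exposure of electrophile to nucleophile.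

Put into the closed form, these times give 20.6% for birch and alder, 18.6% for maple and 17.6% for ash, so this reckoning puts oak first.

The forecast also names oak, because "the flask with the greatest electrophile-time exposure" comes out ahead. Its figures are 20.3% for birch, 20.3% for alder, 23.9% for oak, 17.3% for ash and 18.3% for maple; for oak that is less than the reckoning here.

The simulation puts oak highest at 23.9%, followed by birch 20.3%, alder 20.3%, maple 18.4% and ash 17.3%. At 2.50 min oak holds 6.76 mM of protonated nucleophile, which is its 4.77 mM of leaving group plus the 2.00 mM of buffer acid. The neighbour of ash with 120 mM of nucleophile keeps θ = 1.62 min but has b = 118 mM, so the closed form gives 56.7%, and that flask ends at 55.9%.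

The rate constants are invented; the rest is arithmetic.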